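**Plan**
1. Cuts: the spiro dihydropyran is opened at CH2–C(spiro) and at OCH2–O. Its O–C(iPr)=CH–CH2 part is the 1-oxadiene isopropyl vinyl ketone; the spiro carbon with its OCH2 is an exocyclic, sulfur-activated C=C on the one-carbon bridge of the 8-azabicyclo[4.3.1]decene, one olefination away from a bridge ketone. This retron is what makes an inverse-demand oxa-Diels–Alder reaction possible.
2. Earlier cuts: N–CH2 and CH2–C(α to the bridge ketone) of the piperidine (Mannich/lactam closure), CH2–C(quaternary) of the cyclopentane (enolate alkylation), C(sp2)–C(quaternary) of the cycloheptene (enolate alkenylation), and the side-chain C–C bond at the allylic CH (allylic alkylation).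
3. Forward order: cyclopentene (from 3-ethoxycyclopentenone), then the seven-membered β-keto ester ring, the cyclopentane, the lactam bridge and the spiro dihydropyran; the helpers (PhS, lactam C=O) are then removed and the ester is cleaved.
4. Stereochemistry: the allylic CH comes from a CBS reduction relayed with retention by palladium. It fixes the quaternary bridgehead through cis ring fusion, which fixes the second bridgehead through the lactam bridge. The spiro centre comes from attack on the alkene face over the lactam bridge, and the ester-bearing CH is set last by kinetic protonation.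

Key step: step 14

Assumption: 3 and 23 are taken as purchasable (otherwise one step each from 5-bromopent-1-ene and 3-methylbutan-2-one); from 12 to 26 the carbon α to the methyl ester is carried as both epimers and is made uniform in step 17.

Step 1
Reactants: 1 3-ethoxycyclopent-2-en-1-one
Product: 2 2-bromo-3-ethoxycyclopent-2-en-1-one
Conditions: NBS, CH2Cl2, 0 °C to 25 °C
Reagents that add atoms: N-bromosuccinimide, O=C1CCC(=O)N1Br
Why: Electrophilic α-bromination of a vinylogous ester (the enol-ether β-carbon is the nucleophile) should install the vinylic bromide that later becomes the site of the enolate alkenylation in step 10.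

Step 2
Reactants: 2 2-bromo-3-ethoxycyclopent-2-en-1-one; 3 pent-4-en-1-ylmagnesium bromide
Product: 5 2-bromo-3-(pent-4-en-1-yl)cyclopent-2-en-1-one, via bromomagnesium alkoxide 4 (not isolated)
Conditions: THF, 0 °C; then 1 M HCl, 25 °C
Reagents that add atoms: water, O
Why: Stork–Danheiser transposition: 1,2-addition of the Grignard reagent to the vinylogous ester carbonyl and acid-induced loss of water and ethanol should give the 3-alkyl-2-bromoenone, with the new carbonyl oxygen coming from the aqueous acid.

Step 3
Reactants: 5 2-bromo-3-(pent-4-en-1-yl)cyclopent-2-en-1-one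
Product: 6 (S)-2-bromo-3-(pent-4-en-1-yl)cyclopent-2-en-1-ol
Conditions: (R)-2-methyl-CBS-oxazaborolidine (15 mol %), catecholborane, toluene, −78 °C
Reagents that add atoms: none
Why: Corey–Bakshi–Shibata reduction, for which 2-bromoenones are reliable substrates: with the bromoalkenyl arm as the large group the (R)-catalyst should deliver hydride to the face that gives the (S)-carbinol, the only external source of absolute configuration in the route, and catecholborane at low temperature should spare the terminal alkene.

Step 4
Reactants: 6 (S)-2-bromo-3-(pent-4-en-1-yl)cyclopent-2-en-1-ol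
Product: 7 (S)-2-bromo-3-(pent-4-en-1-yl)cyclopent-2-en-1-yl methyl carbonate
Conditions: ClCO2Me, pyridine, CH2Cl2, 0 °C
Reagents that add atoms: methyl chloroformate, COC(=O)Cl
Why: Routine O-acylation of the secondary allylic alcohol gives the carbonate leaving group for the allylic alkylation without touching the stereocentre.

Step 5
Reactants: 7 (S)-2-bromo-3-(pent-4-en-1-yl)cyclopent-2-en-1-yl methyl carbonate; 8 2,2-dimethyl-1,3-dioxane-4,6-dione
Product: 9 5-[(R)-2-bromo-3-(pent-4-en-1-yl)cyclopent-2-en-1-yl]-2,2-dimethyl-1,3-dioxane-4,6-dione
Conditions: Pd(PPh3)4 (5 mol %), THF, 25 °C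
Reagents that add atoms: none
Why: Tsuji–Trost allylic alkylation with a soft carbon acid: zerovalent palladium should ionize the carbonate with inversion and the enolate of 8 should attack the less substituted allyl terminus anti to the metal, so that the C–C bond forms with net retention, the new allylic CH is (R) and the alkene stays in the tetrasubstituted bromoalkene position.

Step 6
Reactants: 9 5-[(R)-2-bromo-3-(pent-4-en-1-yl)cyclopent-2-en-1-yl]-2,2-dimethyl-1,3-dioxane-4,6-dione
Product: 11 methyl 2-[(R)-2-bromo-3-(pent-4-en-1-yl)cyclopent-2-en-1-yl]prop-2-enoate, via aminomethyl dioxanedione 10 (not isolated)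
Conditions: CH2=NMe2 I, MeOH, 65 °C
Reagents that add atoms: N,N-dimethylmethyleneiminium iodide, C=[N+](C)C.[I-]; methanol, CO
Why: Mannich aminomethylation of the acidic C–H of the dioxanedione followed in the same pot by methanolysis, loss of acetone and decarboxylative elimination of dimethylamine, a known one-pot conversion of monosubstituted 2,2-dimethyl-1,3-dioxane-4,6-diones into α-substituted acrylates.

Step 7
Reactants: 11 methyl 2-[(R)-2-bromo-3-(pent-4-en-1-yl)cyclopent-2-en-1-yl]prop-2-enoate
Product: 12 methyl 2-[(R)-2-bromo-3-(pent-4-en-1-yl)cyclopent-2-en-1-yl]-3-chloropropanoate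
Conditions: HCl (4 M in dioxane), 0 °C to 25 °C
Reagents that add atoms: hydrogen chloride, Cl
Why: Conjugate hydrochlorination of the acrylate should give the β-chloro ester needed as the internal alkylating agent; protonation α to the ester is not controlled, so this carbon is a mixture of epimers until step 17.

Step 8
Reactants: 12 methyl 2-[(R)-2-bromo-3-(pent-4-en-1-yl)cyclopent-2-en-1-yl]-3-chloropropanoate
Product: 14 methyl 2-[(R)-2-bromo-3-(4-oxobutyl)cyclopent-2-en-1-yl]-3-chloropropanoate, via diol 13 (not isolated)
Conditions: OsO4 (2 mol %), NaIO4, 2,6-lutidine, dioxane–H2O, 25 °C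
Reagents that add atoms: osmium tetroxide (catalytic oxygen carrier), O=[Os](=O)(=O)=O; sodium periodate, [Na+].[O-]I(=O)(=O)=O
Why: Lemieux–Johnson oxidative cleavage: the monosubstituted terminal alkene should be dihydroxylated much faster than the tetrasubstituted, bromine-deactivated ring alkene, and periodate cleaves the diol to the aldehyde.

Step 9
Reactants: 14 methyl 2-[(R)-2-bromo-3-(4-oxobutyl)cyclopent-2-en-1-yl]-3-chloropropanoate; 15 ethyl diazoacetate
Product: 16 ethyl 6-[(3R)-2-bromo-3-(3-chloro-1-methoxy-1-oxopropan-2-yl)cyclopent-1-en-1-yl]-3-oxohexanoate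
Conditions: SnCl2 (10 mol %), CH2Cl2, 25 °C
Reagents that add atoms: none
Why: Roskamp reaction: SnCl2-promoted addition of the diazo ester to the aldehyde followed by 1,2-hydride shift and loss of dinitrogen should give the β-keto ester under neutral conditions that spare the alkyl chloride and the vinyl bromide.

Step 10
Reactants: 16 ethyl 6-[(3R)-2-bromo-3-(3-chloro-1-methoxy-1-oxopropan-2-yl)cyclopent-1-en-1-yl]-3-oxohexanoate
Product: 17 ethyl (3R)-3-(3-chloro-1-methoxy-1-oxopropan-2-yl)-5-oxo-1,2,3,4,5,6,7,8-octahydroazulene-4-carboxylate
Conditions: Pd(OAc)2 (5 mol %), 2-(di-tert-butylphosphino)-2'-methylbiphenyl (10 mol %), K3PO4, toluene, 90 °C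
Reagents that add atoms: none
Why: Palladium-catalysed intramolecular α-alkenylation of a 1,3-dicarbonyl enolate (oxidative addition of zerovalent palladium into the vinyl C–Br bond, enolate binding, reductive elimination) should close the seven-membered ring; the new CH between the two carbonyls stays enolizable, so its configuration does not matter.

Step 11
Reactants: 17 ethyl (3R)-3-(3-chloro-1-methoxy-1-oxopropan-2-yl)-5-oxo-1,2,3,4,5,6,7,8-octahydroazulene-4-carboxylate
Product: 18 tricyclic keto diester (5-5-7 carbocycle)
Conditions: Cs2CO3, NaI (10 mol %), DMF, 50 °C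
Reagents that add atoms: none
Why: Intramolecular 5-exo-tet C-alkylation of the β-keto ester enolate by the alkyl iodide formed in situ (Finkelstein exchange): the chain is anchored at the allylic stereocentre and can reach only the enolate face on its own side of the ring-fusion alkene, which should set the quaternary centre with the ring ketone carbon on the face of the chain and the ethoxycarbonyl group on the face of the ring-fusion hydrogen.

Step 12
Reactants: 18 tricyclic keto diester (5-5-7 carbocycle)
Product: 20 bridged keto lactam methyl ester, via amino diester 19 (not isolated)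
Conditions: 1,3,5-trimethyl-1,3,5-triazinane (0.4 equiv), AcOH, 60 °C; then toluene, 110 °C
Reagents that add atoms: 1,3,5-trimethyl-1,3,5-triazinane, CN1CN(C)CN(C)C1
Why: Mannich reaction at the only enolizable α-carbon of the ketone (the other is quaternary) followed by lactamization of the secondary amine onto the adjacent ethyl ester: only the epimer with the aminomethyl arm cis to that ester can close and the α-carbon equilibrates through the enol, so the second bridgehead is dictated by the first.

Step 13
Reactants: 20 bridged keto lactam methyl ester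
Product: 22 exocyclic vinyl sulfide, via lithium silyl alkoxide 21 (not isolated)
Conditions: PhSCH2SiMe3, n-BuLi, THF, 0 °C; then 20, −78 °C to 25 °C; aq. NH4Cl
Reagents that add atoms: (phenylthiomethyl)trimethylsilane, C[Si](C)(C)CSc1ccccc1
Why: Peterson olefination: the small, strongly nucleophilic α-silyl α-thio carbanion should add to the non-enolizable bridge ketone and the β-silyl alkoxide eliminates lithium trimethylsilanolate to give the exocyclic vinyl sulfide, whose geometry is irrelevant.

Step 14
Reactants: 22 exocyclic vinyl sulfide; 23 4-methylpent-1-en-3-one (isopropyl vinyl ketone)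
Product: 24 spiro 2-(phenylthio)-6-isopropyl-3,4-dihydro-2H-pyran lactam ester
Conditions: 23 (8 equiv), Yb(fod)3 [Yb(C10H10F7O2)3] (10 mol %), BHT, toluene, 70 °C, sealed tube
Reagents that add atoms: none
Why: Inverse-electron-demand oxa-Diels–Alder reaction: the s-cis enone 23, its LUMO lowered by the oxophilic lanthanide, is the 4π heterodiene and the sulfur-donor alkene of 22 the 2π partner; bond formation is asynchronous, the enone CH2 terminus attacking the nucleophilic bridge carbon first (thionium character at the CHSPh carbon) before the carbonyl oxygen closes onto that carbon, which fixes the regiochemistry CH2–C(spiro) and O–CH(SPh). The closest known reaction type is the thermal or lanthanide-catalysed cycloaddition of vinyl ketones with vinyl sulfides and enol ethers to 2-thio- or 2-alkoxy-3,4-dihydro-2H-pyrans, including β,β-disubstituted donors that give a quaternary C-3. The dihydropyran ring closes in the [4+2] mode (in the stepwise limit a Michael addition followed by six-membered O-capture of the thionium ion, the four-membered C-capture being strained and reversible). The spiro stereocentre is controlled by the bicycle: the enone should approach the exocyclic alkene on the face over the three-atom lactam bridge (planar N–C=O, a single axial H) and not over the four-carbon bridge, which carries the CH2–CH2 unit, the fused cyclopentane and its ester, so that the new CH2 lies syn to the lactam and the sulfur-bearing carbon syn to the cycloheptene. The anomeric CH(SPh) centre forms as a mixture and is erased in step 15. The step needs regioselectivity (secured by the sulfur donor), facial selectivity (secured by the unequal bridges) and chemoselectivity for the donor alkene over the tetrasubstituted ring alkene (which has no donor and is inert toward the electron-poor heterodiene).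

Step 15
Reactants: 24 spiro 2-(phenylthio)-6-isopropyl-3,4-dihydro-2H-pyran lactam ester
Product: 25 spiro dihydropyran lactam methyl ester
Conditions: Bu3SnH, AIBN, toluene, 100 °C
Reagents that add atoms: none
Why: Radical reductive desulfurization of an O,S-acetal: the stannyl radical abstracts the phenylthio group, the α-alkoxy radical is quenched by hydrogen transfer, and the neutral chain conditions should leave the enol ether, lactam and ester intact while erasing the anomeric stereocentre.

Step 16
Reactants: 25 spiro dihydropyran lactam methyl ester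
Product: 26 spiro dihydropyran N-methylpiperidine methyl ester
Conditions: [IrCl(C8H14)2]2 (1 mol %), Et2SiH2, toluene, 25 °C to 60 °C
Reagents that add atoms: none
Why: Iridium-catalysed hydrosilylation of a tertiary amide to the amine, a neutral deoxygenative reduction that should be chemoselective for the lactam over the methyl ester and compatible with the acid-sensitive enol ether, unmasks the N-methylpiperidine.

Step 17
Reactants: 26 spiro dihydropyran N-methylpiperidine methyl ester
Product: 28 methyl ester of the target, via lithium enolate 27 (not isolated)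
Conditions: LiN(iPr)2, THF, −78 °C; then 2,6-di-tert-butyl-4-methylphenol, −78 °C; aq. NH4Cl
Reagents that add atoms: none
Why: Deprotonation and kinetic protonation of the ester: the planar lithium enolate should take up the proton on the cyclopentane face remote from the spiro-substituted one-carbon bridge, which places the new hydrogen cis to the ring-fusion hydrogen and the ester on the more hindered face as in the target and converges both epimers to one.

Step 18
Reactants: 28 methyl ester of the target
Product: 29 target acid CNP0237695.1
Conditions: Me3SnOH, ClCH2CH2Cl, 80 °C; pH 7 phosphate buffer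
Reagents that add atoms: trimethyltin hydroxide (regenerated from water on work-up), C[Sn](C)(C)O
Why: Trimethyltin hydroxide ester cleavage under neutral conditions, chosen because it should not epimerize the α-stereocentre just set and avoids the aqueous acid that would hydrolyse the enol ether.

**Compound list**
1 | 3-ethoxycyclopent-2-en-1-one | CCOC1=CC(=O)CC1 | starting material
2 | 2-bromo-3-ethoxycyclopent-2-en-1-one | CCOC1=C(Br)C(=O)CC1 | intermediate
3 | pent-4-en-1-ylmagnesium bromide | C=CCCC[Mg]Br | starting material
4 | bromomagnesium 2-bromo-3-ethoxy-1-(pent-4-en-1-yl)cyclopent-2-en-1-olate (racemic) | CCOC1=C(Br)C(O[Mg]Br)(CCCC=C)CC1 | intermediate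
5 | 2-bromo-3-(pent-4-en-1-yl)cyclopent-2-en-1-one | O=C1CCC(CCCC=C)=C1Br | intermediate
6 | (S)-2-bromo-3-(pent-4-en-1-yl)cyclopent-2-en-1-ol | C=CCCCC1=C(Br)[C@H](CC1)O | intermediate
7 | (S)-2-bromo-3-(pent-4-en-1-yl)cyclopent-2-en-1-yl methyl carbonate | C=CCCCC1=C(Br)[C@H](CC1)OC(=O)OC | intermediate
8 | 2,2-dimethyl-1,3-dioxane-4,6-dione | CC1(C)OC(=O)CC(=O)O1 | starting material
9 | 5-[(R)-2-bromo-3-(pent-4-en-1-yl)cyclopent-2-en-1-yl]-2,2-dimethyl-1,3-dioxane-4,6-dione | C=CCCCC1=C(Br)[C@H](CC1)C2C(=O)OC(C)(C)OC2=O | intermediate
10 | 5-[(R)-2-bromo-3-(pent-4-en-1-yl)cyclopent-2-en-1-yl]-5-[(dimethylamino)methyl]-2,2-dimethyl-1,3-dioxane-4,6-dione (formed as its hydroiodide) | C=CCCCC1=C(Br)[C@H](CC1)C2(CN(C)C)C(=O)OC(C)(C)OC2=O | intermediate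
11 | methyl 2-[(R)-2-bromo-3-(pent-4-en-1-yl)cyclopent-2-en-1-yl]prop-2-enoate | C=CCCCC1=C(Br)[C@H](CC1)C(=C)C(=O)OC | intermediate
12 | methyl 2-[(R)-2-bromo-3-(pent-4-en-1-yl)cyclopent-2-en-1-yl]-3-chloropropanoate (both epimers at C-2 of the propanoate) | C=CCCCC1=C(Br)[C@H](CC1)C(CCl)C(=O)OC | intermediate
13 | methyl 2-[(R)-2-bromo-3-(4,5-dihydroxypentyl)cyclopent-2-en-1-yl]-3-chloropropanoate (diol, epimer mixture) | OCC(O)CCCC1=C(Br)[C@H](CC1)C(CCl)C(=O)OC | intermediate
14 | methyl 2-[(R)-2-bromo-3-(4-oxobutyl)cyclopent-2-en-1-yl]-3-chloropropanoate (both epimers at C-2 of the propanoate) | O=CCCCC1=C(Br)[C@H](CC1)C(CCl)C(=O)OC | intermediate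
15 | ethyl diazoacetate | CCOC(=O)C=[N+]=[N-] | starting material
16 | ethyl 6-[(3R)-2-bromo-3-(3-chloro-1-methoxy-1-oxopropan-2-yl)cyclopent-1-en-1-yl]-3-oxohexanoate (both side-chain epimers) | CCOC(=O)CC(=O)CCCC1=C(Br)[C@H](CC1)C(CCl)C(=O)OC | intermediate
17 | ethyl (3R)-3-(3-chloro-1-methoxy-1-oxopropan-2-yl)-5-oxo-1,2,3,4,5,6,7,8-octahydroazulene-4-carboxylate (C-4 enolizable, both side-chain epimers) | CCOC(=O)C1C(=O)CCCC2=C1[C@H](CC2)C(CCl)C(=O)OC | intermediate
18 | tricyclic keto diester: 5-5-7 carbocycle with ring-fusion C=C, ketone in the seven-membered ring, CO2Et on the quaternary α-carbon (on the face of the ring-fusion H) and CO2Me on the cyclopentane (both epimers at the CO2Me carbon) | O=C1CCCC2=C3[C@H](CC2)C(C(=O)OC)C[C@@]31C(=O)OCC | intermediate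
19 | amino diester: Mannich base of 18 carrying CH2NHCH3 on the α-CH of the ketone (epimer mixture) | O=C1C(CNC)CCC2=C3[C@H](CC2)C(C(=O)OC)C[C@@]31C(=O)OCC | intermediate
20 | bridged keto lactam methyl ester: 8-methyl-8-azabicyclo[4.3.1]dec-2-ene-9,10-dione core fused to the cyclopentene and to the CO2Me-bearing cyclopentane (both epimers at the CO2Me carbon) | O=C1[C@@H]2CCC3=C4[C@H](CC3)C(C(=O)OC)C[C@@]41C(=O)N(C)C2 | intermediate
21 | lithium alkoxide adduct of 20: bridge carbon bearing OLi and CH(SPh)SiMe3 (mixture at the two new centres) | [Li+].[O-]C1(C(Sc2ccccc2)[Si](C)(C)C)[C@@H]3CCC4=C5[C@H](CC4)C(C(=O)OC)C[C@@]51C(=O)N(C)C3 | intermediate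
22 | exocyclic vinyl sulfide: (phenylthio)methylidene on the one-carbon bridge of the lactam ester (either alkene geometry) | c1ccccc1SC=C2[C@@H]3CCC4=C5[C@H](CC4)C(C(=O)OC)C[C@@]52C(=O)N(C)C3 | intermediate
23 | 4-methylpent-1-en-3-one (isopropyl vinyl ketone) | CC(C)C(=O)C=C | starting material
24 | spiro 2-(phenylthio)-6-isopropyl-3,4-dihydro-2H-pyran lactam ester (spiro at pyran C-3; mixture at the S-bearing carbon) | CC(C)C1=CC[C@@]2(C(Sc5ccccc5)O1)[C@@H]1CCC3=C4[C@H](CC3)C(C(=O)OC)C[C@@]42C(=O)N(C)C1 | intermediate
25 | spiro dihydropyran lactam methyl ester (both epimers at the CO2Me carbon) | CC(C)C1=CC[C@@]2(CO1)[C@@H]1CCC3=C4[C@H](CC3)C(C(=O)OC)C[C@@]42C(=O)N(C)C1 | intermediate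
26 | spiro dihydropyran N-methylpiperidine methyl ester (both epimers at the CO2Me carbon) | CC(C)C1=CC[C@@]2(CO1)[C@@H]1CCC3=C4[C@H](CC3)C(C(=O)OC)C[C@@]42CN(C)C1 | intermediate
27 | lithium enolate of 26 | [Li+].CC(C)C1=CC[C@@]2(CO1)[C@@H]1CCC3=C4[C@H](CC3)C(=C([O-])OC)C[C@@]42CN(C)C1 | intermediate
28 | methyl ester of the target (single epimer; ester cis to the spiro carbon and trans to the CH2N arm) | CC(C)C1=CC[C@@]2(CO1)[C@@H]1CCC3=C4[C@H](CC3)[C@H](C(=O)OC)C[C@@]42CN(C)C1 | intermediate
29 | target acid CNP0237695.1 | CC(C)C1=CC[C@@]2(CO1)[C@@H]1CCC3=C4[C@H](CC3)[C@H](C(=O)O)C[C@@]42CN(C)C1 | target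

**Count**
Total steps: 18. Longest linear sequence: 18 steps (1 to 29).

**Steps most likely to fail**

(a) Step 14. The bond to the fully substituted bridge carbon may form too slowly, so that the vinyl ketone oligomerizes; the zwitterion may collapse to a cyclobutane; or the enone may approach the wrong face. The fallback builds the ring stepwise, sets out from 22 and returns at 25. The vinyl sulfide 22 is hydrolysed (TiCl4, H2O, MeCN) to the bridge aldehyde F1. Base- or enamine-mediated Michael addition of F1 to 23 (DBU or pyrrolidine, catalytic) creates the quaternary centre by the same facial argument and gives the keto aldehyde F2. Chemoselective reduction of the aldehyde (NaBH4, MeOH, −40 °C) gives the hydroxy ketone F3. Acid-catalysed cyclodehydration (pyridinium tosylate, toluene, 4 Å sieves, 80 °C) then gives the enol ether 25, whose ring oxygen is the former aldehyde oxygen.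

(b) Step 13. The bulky α-silyl carbanion may add too slowly to the hindered bridge ketone, with competing attack on the methyl ester or deprotonation next to it. The fallback sets out from 20 and returns at 25. Wittig methoxymethylenation of 20 (Ph3P=CHOMe from (methoxymethyl)triphenylphosphonium chloride and KN(SiMe3)2, THF, 0 °C to 50 °C) gives the methyl enol ether F4. F4 serves as the 2π partner for 23 under the conditions of step 14 and gives the 2-methoxy acetal F5. Ionic hydrogenolysis of the anomeric methoxy group (Et3SiH, Me3SiOTf, CH2Cl2, −78 °C) then gives 25.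

(c) Step 17. Enolization may be incomplete, or the two faces of the enolate may be poorly discriminated in the protonation, leaving the epimer with the ester on the wrong face. The fallback sets out from 26 and returns directly at 29. The epimer mixture 26 is submitted to diastereomer-selective enzymatic hydrolysis with a carboxylesterase (pig liver esterase or a screened lipase, phosphate buffer pH 7.5 with MeCN, 30 °C), chosen to accept only the epimer with the target configuration. The unreacted ester epimer is recovered, re-equilibrated (NaOMe, MeOH) and resubmitted; no new compound is formed.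

**Further compounds**
F1 | step 14 | bridge aldehyde: formyl group on the one-carbon bridge of the lactam ester (epimers at the bridge carbon) | O=CC2[C@@H]3CCC4=C5[C@H](CC4)C(C(=O)OC)C[C@@]52C(=O)N(C)C3
F2 | step 14 | keto aldehyde: bridge carbon bearing CHO and CH2CH2C(=O)CH(CH3)2 | CC(C)C(=O)CC[C@@]2(C=O)[C@@H]3CCC4=C5[C@H](CC4)C(C(=O)OC)C[C@@]52C(=O)N(C)C3
F3 | step 14 | hydroxy ketone: bridge carbon bearing CH2OH and CH2CH2C(=O)CH(CH3)2 | CC(C)C(=O)CC[C@@]2(CO)[C@@H]3CCC4=C5[C@H](CC4)C(C(=O)OC)C[C@@]52C(=O)N(C)C3
F4 | step 13 | methyl enol ether: methoxymethylidene on the one-carbon bridge of the lactam ester | COC=C2[C@@H]3CCC4=C5[C@H](CC4)C(C(=O)OC)C[C@@]52C(=O)N(C)C3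
F5 | step 13 | spiro 2-methoxy-6-isopropyl-3,4-dihydro-2H-pyran lactam ester | CC(C)C1=CC[C@@]2(C(OC)O1)[C@@H]1CCC3=C4[C@H](CC3)C(C(=O)OC)C[C@@]42C(=O)N(C)C1
F0 | step 17 | none | none
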